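**Plan**
- Retrosynthetic cuts, in order: the two MOM ethers and the C4 ketone (back to a C4 carbinol); the aryl ether bond O1–C8a of ring C; the C2–C3 bond (aldol); the C8 prenyl group (allyl Claisen rearrangement, then cross-metathesis).
- Enabling feature: O1 links the stereogenic carbinol carbon C2 to aromatic carbon C8a of ring A, so the C2 oxygen of an open-chain 1,3-diol can be arylated at C8a while the C2–O bond stays intact.
- Forward: ring A is bought as an acetophenone and dressed (MOM at the future 5-oxygen, allyl then prenyl at C8, triflate at C8a). The C2–C3 bond joins it to the ring B aldehyde, with reduction in the same flask. Ring C then closes by palladium-catalysed C–O coupling, and oxidation at C4 plus acetal cleavage finish the synthesis.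
- Stereochemistry: C2 (S) comes from a reagent-controlled boron aldol addition and is carried through with retention; the C4 carbinol centre is temporary and is erased by oxidation.

Key step: step 8

Assumption: 2',6'-dihydroxy-4'-methoxyacetophenone (1) is a catalogue compound and is bought; flavanone numbering (O1, C2 to C8a, primed positions for ring B) is used for ring positions throughout.

**Step 1**
Reactants: 1 2',6'-dihydroxy-4'-methoxyacetophenone
Product: 2 2'-hydroxy-4'-methoxy-6'-(methoxymethoxy)acetophenone
Conditions: MOMCl (1.1 equiv), iPr2NEt, CH2Cl2, 0 °C → rt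
Reagents that add atoms: chloromethyl methyl ether (MOMCl), COCCl
Why: Base-mediated O-alkylation (Williamson type) of a symmetric diol, so regiochemistry is not an issue, and it should stop at the mono-ether because the remaining hydroxyl is held in a hydrogen bond to the acetyl carbonyl.

**Step 2**
Reactants: 2 2'-hydroxy-4'-methoxy-6'-(methoxymethoxy)acetophenone; 3 allyl bromide
Product: 4 2'-allyloxy-4'-methoxy-6'-(methoxymethoxy)acetophenone
Conditions: K2CO3, DMF, 60 °C
Reagents that add atoms: none
Why: Williamson ether synthesis in which carbonate in a dipolar aprotic solvent at 60 °C is enough to break the chelate and allylate the last phenol, while the MOM ether and the ketone are inert.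

**Step 3**
Reactants: 4 2'-allyloxy-4'-methoxy-6'-(methoxymethoxy)acetophenone
Product: 6 3'-allyl-2'-hydroxy-4'-methoxy-6'-(methoxymethoxy)acetophenone, via ortho-dienone 5 (not isolated)
Conditions: PhNEt2, 190 °C, sealed tube, Ar
Reagents that add atoms: none
Why: Aromatic Claisen rearrangement in which the [3,3] shift can only deliver the allyl group to the single free ortho position (the other ortho carbon carries the acetyl group), and tautomerisation of dienone 5 restores the arene, which places the future C8 side chain next to the carbon that becomes C8a.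

**Step 4**
Reactants: 6 3'-allyl-2'-hydroxy-4'-methoxy-6'-(methoxymethoxy)acetophenone
Product: 7 2-acetyl-6-allyl-5-methoxy-3-(methoxymethoxy)phenyl triflate
Conditions: Tf2O, pyridine, CH2Cl2, −10 → 0 °C
Reagents that add atoms: trifluoromethanesulfonic anhydride (Tf2O), O=S(=O)(OS(=O)(=O)C(F)(F)F)C(F)(F)F
Why: O-Sulfonylation of a chelated 2-hydroxyaryl ketone with Tf2O/pyridine is standard, and the buffered, cold conditions spare the MOM acetal and the allyl group while turning C8a into the electrophilic site for the later ring closure.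

**Step 5**
Reactants: 7 2-acetyl-6-allyl-5-methoxy-3-(methoxymethoxy)phenyl triflate; 8 2-methylbut-2-ene
Product: 9 2-acetyl-5-methoxy-3-(methoxymethoxy)-6-(3-methylbut-2-en-1-yl)phenyl triflate
Conditions: second-generation Grubbs catalyst (H2IMes)(PCy3)Cl2Ru=CHPh (3 mol %), 2-methylbut-2-ene/CH2Cl2, 40 °C, sealed tube
Reagents that add atoms: none
Why: Olefin cross-metathesis in which a large excess of 2-methylbut-2-ene converts the terminal allyl olefin into the trisubstituted prenyl olefin with loss of propene, the aryl triflate, ketone and acetal being tolerated by the ruthenium carbene.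

**Step 6**
Reactants: 10 isovanillin
Product: 11 4-methoxy-3-(methoxymethoxy)benzaldehyde
Conditions: MOMCl, iPr2NEt, CH2Cl2, 0 °C → rt
Reagents that add atoms: chloromethyl methyl ether (MOMCl), COCCl
Why: Routine O-alkylation of the single free phenol to give an acetal that survives boron enolates, hydride, hot phosphate base and periodinane oxidation.

**Step 7**
Reactants: 9 2-acetyl-5-methoxy-3-(methoxymethoxy)-6-(3-methylbut-2-en-1-yl)phenyl triflate; 11 4-methoxy-3-(methoxymethoxy)benzaldehyde
Product: 14 (1R,3S)-syn-1,3-diol aryl triflate (1-aryl A, 3-aryl B propane-1,3-diol), via boron enolate 12 (not isolated), via boron aldolate 13 (not isolated)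
Conditions: (+)-Ipc2BCl (1.5 equiv), Et3N, Et2O, 0 °C; 11, −78 → −20 °C; LiBH4, −78 → −40 °C; then H2O2, pH 7 buffer, MeOH, 0 °C
Reagents that add atoms: none
Why: Diisopinocampheylboron-mediated aldol addition followed by hydride reduction of the boron aldolate in the same flask, in which the isopinocampheyl groups of (+)-Ipc2BCl (from (−)-α-pinene) should steer the unsubstituted enol borinate 12 to the Si face of aldehyde 11 through a cyclic boron-bound transition state, setting the future C2 as S, and LiBH4 then attacks the six-membered boron chelate 13 to give the 1,3-syn diol whose C4 configuration is erased later.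

**Step 8**
Reactants: 14 (1R,3S)-syn-1,3-diol aryl triflate
Product: 15 (2S,4R)-7-methoxy-2-[4-methoxy-3-(methoxymethoxy)phenyl]-5-(methoxymethoxy)-8-(3-methylbut-2-en-1-yl)chroman-4-ol
Conditions: Pd(OAc)2 (5 mol %), 2-(di-tert-butylphosphino)-1,1'-binaphthyl (7 mol %), K3PO4 (2 equiv), toluene, 80 °C
Reagents that add atoms: none
Why: Pd(OAc)2 is reduced in the flask to zerovalent palladium, which inserts into the C8a–OTf bond; the C2 hydroxyl then binds the arylpalladium centre (divalent palladium), is deprotonated by phosphate, and C–O reductive elimination forms the O1–C8a bond. The closest known reaction type is the palladium-catalysed intramolecular etherification of aryl halides and sulfonates bearing a pendant secondary alcohol, which gives chromans under bulky di-tert-butyl(biaryl)phosphine ligation. Ring C, the only ring formed, closes as a six-membered ring by reductive elimination from a seven-membered aryl(alkoxo)palladium chelate. No stereocentre is created: the C2–O bond is never broken, so C2 keeps its S configuration, and C4 is untouched. The step needs the C2 hydroxyl to win over the C4 hydroxyl and C–O bond formation to win over β-hydride elimination; ring size secures the first (the C4 alkoxide could only close a four-membered ring, and its five-membered chelate simply reverts), while the bulky ligand and the two ortho substituents flanking C8a (prenyl and the side chain) speed reductive elimination enough for the second, and the weak, insoluble phosphate base keeps free alkoxide, and with it attack on the triflate sulfur, to a minimum.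

**Step 9**
Reactants: 15 (2S,4R)-flavan-4-ol, 5-O-MOM and 3'-O-MOM protected
Product: 16 (2S)-7-methoxy-2-[4-methoxy-3-(methoxymethoxy)phenyl]-5-(methoxymethoxy)-8-(3-methylbut-2-en-1-yl)chroman-4-one
Conditions: Dess–Martin periodinane, CH2Cl2, 0 °C → rt
Reagents that add atoms: none
Why: Dess–Martin oxidation of the benzylic secondary alcohol under essentially neutral conditions gives the ketone without touching the prenyl olefin or the acetals, and C2 cannot be scrambled because no base is present to open the pyranone ring by retro-oxa-Michael reaction.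

**Step 10**
Reactants: 16 (2S)-flavanone, 5-O-MOM and 3'-O-MOM protected
Product: 17 (2S)-5-hydroxy-2-(3-hydroxy-4-methoxyphenyl)-7-methoxy-8-(3-methylbut-2-en-1-yl)chroman-4-one (CNP0228678.1)
Conditions: HCl (ca. 2 M) in MeOH, rt
Reagents that add atoms: none
Why: Acid-catalysed acetal methanolysis removes both MOM ethers, the peri one being assisted by the C4 carbonyl, under conditions mild enough that the prenyl olefin (which has no free ortho hydroxyl to cyclise onto) and the C2 benzylic ether should survive.

**Compound list**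
1 | 1-(2,6-dihydroxy-4-methoxyphenyl)ethanone (2',6'-dihydroxy-4'-methoxyacetophenone) | CC(=O)c1c(O)cc(OC)cc1O | starting material
2 | 1-[2-hydroxy-4-methoxy-6-(methoxymethoxy)phenyl]ethanone | CC(=O)c1c(O)cc(OC)cc1OCOC | intermediate
3 | allyl bromide (3-bromoprop-1-ene) | C=CCBr | starting material
4 | 1-[2-(allyloxy)-4-methoxy-6-(methoxymethoxy)phenyl]ethanone | CC(=O)c1c(OCC=C)cc(OC)cc1OCOC | intermediate
5 | 2-acetyl-6-allyl-5-methoxy-3-(methoxymethoxy)cyclohexa-2,4-dien-1-one (racemic ortho-dienone, not isolated) | CC(=O)C1=C(OCOC)C=C(OC)C(CC=C)C1=O | intermediate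
6 | 1-[3-allyl-2-hydroxy-4-methoxy-6-(methoxymethoxy)phenyl]ethanone | CC(=O)c1c(O)c(CC=C)c(OC)cc1OCOC | intermediate
7 | 2-acetyl-6-allyl-5-methoxy-3-(methoxymethoxy)phenyl trifluoromethanesulfonate | CC(=O)c1c(OS(=O)(=O)C(F)(F)F)c(CC=C)c(OC)cc1OCOC | intermediate
8 | 2-methylbut-2-ene | CC=C(C)C | starting material
9 | 2-acetyl-5-methoxy-3-(methoxymethoxy)-6-(3-methylbut-2-en-1-yl)phenyl trifluoromethanesulfonate | CC(=O)c1c(OS(=O)(=O)C(F)(F)F)c(CC=C(C)C)c(OC)cc1OCOC | intermediate
10 | isovanillin (3-hydroxy-4-methoxybenzaldehyde) | COc1ccc(C=O)cc1O | starting material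
11 | 4-methoxy-3-(methoxymethoxy)benzaldehyde | COc1ccc(C=O)cc1OCOC | intermediate
12 | diisopinocampheylboron enolate of 9 (Ipc groups derived from (−)-α-pinene; not isolated) | C=C(OB([C@H]1C[C@H]2C[C@@H]([C@@H]1C)C2(C)C)[C@H]3C[C@H]4C[C@@H]([C@@H]3C)C4(C)C)c5c(OS(=O)(=O)C(F)(F)F)c(CC=C(C)C)c(OC)cc5OCOC | intermediate
13 | (S)-configured diisopinocampheylboron aldolate of the β-hydroxy ketone from 9 and 11 (not isolated) | COc1ccc(cc1OCOC)[C@H](CC(=O)c2c(OS(=O)(=O)C(F)(F)F)c(CC=C(C)C)c(OC)cc2OCOC)OB([C@H]3C[C@H]4C[C@@H]([C@@H]3C)C4(C)C)[C@H]5C[C@H]6C[C@@H]([C@@H]5C)C6(C)C | intermediate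
14 | 2-[(1R,3S)-1,3-dihydroxy-3-[4-methoxy-3-(methoxymethoxy)phenyl]propyl]-5-methoxy-3-(methoxymethoxy)-6-(3-methylbut-2-en-1-yl)phenyl trifluoromethanesulfonate (syn-diol) | COc1ccc([C@@H](O)C[C@@H](O)c2c(OCOC)cc(OC)c(CC=C(C)C)c2OS(=O)(=O)C(F)(F)F)cc1OCOC | intermediate
15 | (2S,4R)-7-methoxy-2-[4-methoxy-3-(methoxymethoxy)phenyl]-5-(methoxymethoxy)-8-(3-methylbut-2-en-1-yl)-3,4-dihydro-2H-chromen-4-ol (2,4-trans) | COc1ccc([C@@H]2C[C@@H](O)c3c(OCOC)cc(OC)c(CC=C(C)C)c3O2)cc1OCOC | intermediate
16 | (2S)-7-methoxy-2-[4-methoxy-3-(methoxymethoxy)phenyl]-5-(methoxymethoxy)-8-(3-methylbut-2-en-1-yl)-2,3-dihydro-4H-chromen-4-one | COc1ccc([C@@H]2CC(=O)c3c(OCOC)cc(OC)c(CC=C(C)C)c3O2)cc1OCOC | intermediate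
17 | (2S)-5-hydroxy-2-(3-hydroxy-4-methoxyphenyl)-7-methoxy-8-(3-methylbut-2-en-1-yl)-2,3-dihydro-4H-chromen-4-one | COc1ccc([C@@H]2CC(=O)c3c(O)cc(OC)c(CC=C(C)C)c3O2)cc1O | target

**Step count**
Total: 10 steps. Longest linear sequence: 9 steps (steps 1 to 5, then 7 to 10); step 6 is the one-step side branch.

**Steps most likely to fail**

1. Step 8 (ring closure). Oxidative addition into an electron-rich triflate flanked by two ortho substituents may be slow. While it is slow, the triflate can be lost by S–O cleavage or by transfer to the neighbouring C4 alkoxide. β-Hydride elimination from the bound alkoxide would give the reduced arene, and the prenyl olefin may hold the arylpalladium species in an unproductive chelate.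
Fallback (sets out from 6, returns at 17): the ring is built first and C2 is set afterwards by conjugate arylation. Cross-metathesis of 6 with 8 under the conditions of step 5 should give 1-[2-hydroxy-4-methoxy-6-(methoxymethoxy)-3-(3-methylbut-2-en-1-yl)phenyl]ethanone F1. Condensation with N,N-dimethylformamide dimethyl acetal in toluene at 90 °C gives the enaminone (E)-3-(dimethylamino)-1-[2-hydroxy-4-methoxy-6-(methoxymethoxy)-3-(3-methylbut-2-en-1-yl)phenyl]prop-2-en-1-one F2. Brief treatment with a weak acid (pyridinium p-toluenesulfonate or silica gel) cyclises it, with loss of dimethylamine, to the chromone 7-methoxy-5-(methoxymethoxy)-8-(3-methylbut-2-en-1-yl)-4H-chromen-4-one F3. Rhodium-catalysed enantioselective 1,4-addition of commercial 3-hydroxy-4-methoxyphenylboronic acid ([Rh(OH)(cod)]2, chiral biaryl bisphosphine of the antipode that delivers the aryl group to give 2S, aqueous toluene), a known entry to flavanones from chromones, then gives (2S)-2-(3-hydroxy-4-methoxyphenyl)-7-methoxy-5-(methoxymethoxy)-8-(3-methylbut-2-en-1-yl)chroman-4-one F4. The acid treatment of step 10 removes its single MOM group to give 17.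

2. Step 7 (aldol addition and reduction). Facial discrimination by the boron reagent may be incomplete for a methyl ketone enolate; the sense and level of induction are to be checked on 14 (for example by Mosher ester analysis). The hindered, chelated ketone may also be reduced only sluggishly.
Fallback (sets out from 14, returns at 16): diol of insufficient enantiopurity is not discarded. Excess Dess–Martin periodinane oxidises both carbinols to the 1,3-diketone 2-{3-[4-methoxy-3-(methoxymethoxy)phenyl]-3-oxopropanoyl}-5-methoxy-3-(methoxymethoxy)-6-(3-methylbut-2-en-1-yl)phenyl trifluoromethanesulfonate F5, which erases both centres. Ruthenium-catalysed asymmetric transfer hydrogenation with RuCl[(S,S)-TsDPEN](p-cymene) in HCO2H/Et3N, a reaction known to turn 1,3-diaryl-1,3-diketones into anti-1,3-diols under catalyst control, should then give 2-[(1S,3S)-1,3-dihydroxy-3-[4-methoxy-3-(methoxymethoxy)phenyl]propyl]-5-methoxy-3-(methoxymethoxy)-6-(3-methylbut-2-en-1-yl)phenyl trifluoromethanesulfonate F6. If the hindered ring A carbonyl lags, NaBH4 finishes it; its configuration is of no consequence, and the other epimer is 14 itself. F6 cyclises under the conditions of step 8 to (2S,4S)-7-methoxy-2-[4-methoxy-3-(methoxymethoxy)phenyl]-5-(methoxymethoxy)-8-(3-methylbut-2-en-1-yl)chroman-4-ol F7, the C4 epimer of 15. The oxidation of step 9 converges on 16.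

3. Step 10 (deprotection). The non-chelated 3'-O-MOM ether cleaves more slowly than the peri one. During that time acid may ionise the C2 benzylic ether (stabilised by the para methoxy group), which opens ring C and erodes enantiopurity, or may add across the prenyl olefin.
Fallback (sets out from 10, returns at 17): the ring B phenol is carried as a silyl ether, so the only acetal left at the end is the chelated one. Isovanillin 10 with TBSCl and imidazole in DMF gives 3-(tert-butyldimethylsilyloxy)-4-methoxybenzaldehyde F8. Under the conditions of step 7, enolate 12 adds to F8 to give the silyl-bearing boron aldolate F9 (not isolated), which is reduced to 2-[(1R,3S)-3-[3-(tert-butyldimethylsilyloxy)-4-methoxyphenyl]-1,3-dihydroxypropyl]-5-methoxy-3-(methoxymethoxy)-6-(3-methylbut-2-en-1-yl)phenyl trifluoromethanesulfonate F10. The conditions of step 8 give (2S,4R)-2-[3-(tert-butyldimethylsilyloxy)-4-methoxyphenyl]-7-methoxy-5-(methoxymethoxy)-8-(3-methylbut-2-en-1-yl)chroman-4-ol F11, and those of step 9 give (2S)-2-[3-(tert-butyldimethylsilyloxy)-4-methoxyphenyl]-7-methoxy-5-(methoxymethoxy)-8-(3-methylbut-2-en-1-yl)chroman-4-one F12. Very dilute methanolic HCl at 0 °C should remove the carbonyl-assisted peri acetal alone to give (2S)-2-[3-(tert-butyldimethylsilyloxy)-4-methoxyphenyl]-5-hydroxy-7-methoxy-8-(3-methylbut-2-en-1-yl)chroman-4-one F13. Et3N·3HF in MeCN at rt, a non-basic fluoride source, then removes the silyl group to give 17.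

**Further compounds**
F1 | step 8 | 1-[2-hydroxy-4-methoxy-6-(methoxymethoxy)-3-(3-methylbut-2-en-1-yl)phenyl]ethanone | CC(=O)c1c(O)c(CC=C(C)C)c(OC)cc1OCOC
F2 | step 8 | (E)-3-(dimethylamino)-1-[2-hydroxy-4-methoxy-6-(methoxymethoxy)-3-(3-methylbut-2-en-1-yl)phenyl]prop-2-en-1-one | CN(C)/C=C/C(=O)c1c(O)c(CC=C(C)C)c(OC)cc1OCOC
F3 | step 8 | 7-methoxy-5-(methoxymethoxy)-8-(3-methylbut-2-en-1-yl)-4H-chromen-4-one | COCOc1cc(OC)c(CC=C(C)C)c2occc(=O)c12
F4 | step 8 | (2S)-2-(3-hydroxy-4-methoxyphenyl)-7-methoxy-5-(methoxymethoxy)-8-(3-methylbut-2-en-1-yl)chroman-4-one | COc1ccc([C@@H]2CC(=O)c3c(OCOC)cc(OC)c(CC=C(C)C)c3O2)cc1O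
F5 | step 7 | 2-{3-[4-methoxy-3-(methoxymethoxy)phenyl]-3-oxopropanoyl}-5-methoxy-3-(methoxymethoxy)-6-(3-methylbut-2-en-1-yl)phenyl trifluoromethanesulfonate | COc1ccc(C(=O)CC(=O)c2c(OS(=O)(=O)C(F)(F)F)c(CC=C(C)C)c(OC)cc2OCOC)cc1OCOC
F6 | step 7 | 2-[(1S,3S)-1,3-dihydroxy-3-[4-methoxy-3-(methoxymethoxy)phenyl]propyl]-5-methoxy-3-(methoxymethoxy)-6-(3-methylbut-2-en-1-yl)phenyl trifluoromethanesulfonate | COc1ccc([C@@H](O)C[C@H](O)c2c(OCOC)cc(OC)c(CC=C(C)C)c2OS(=O)(=O)C(F)(F)F)cc1OCOC
F7 | step 7 | (2S,4S)-7-methoxy-2-[4-methoxy-3-(methoxymethoxy)phenyl]-5-(methoxymethoxy)-8-(3-methylbut-2-en-1-yl)chroman-4-ol | COc1ccc([C@@H]2C[C@H](O)c3c(OCOC)cc(OC)c(CC=C(C)C)c3O2)cc1OCOC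
F8 | step 10 | 3-(tert-butyldimethylsilyloxy)-4-methoxybenzaldehyde | COc1ccc(C=O)cc1O[Si](C)(C)C(C)(C)C
F9 | step 10 | (S)-configured diisopinocampheylboron aldolate from 12 and F8 (not isolated) | COc1ccc(cc1O[Si](C)(C)C(C)(C)C)[C@H](CC(=O)c2c(OS(=O)(=O)C(F)(F)F)c(CC=C(C)C)c(OC)cc2OCOC)OB([C@H]3C[C@H]4C[C@@H]([C@@H]3C)C4(C)C)[C@H]5C[C@H]6C[C@@H]([C@@H]5C)C6(C)C
F10 | step 10 | 2-[(1R,3S)-3-[3-(tert-butyldimethylsilyloxy)-4-methoxyphenyl]-1,3-dihydroxypropyl]-5-methoxy-3-(methoxymethoxy)-6-(3-methylbut-2-en-1-yl)phenyl trifluoromethanesulfonate | COc1ccc([C@@H](O)C[C@@H](O)c2c(OCOC)cc(OC)c(CC=C(C)C)c2OS(=O)(=O)C(F)(F)F)cc1O[Si](C)(C)C(C)(C)C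
F11 | step 10 | (2S,4R)-2-[3-(tert-butyldimethylsilyloxy)-4-methoxyphenyl]-7-methoxy-5-(methoxymethoxy)-8-(3-methylbut-2-en-1-yl)chroman-4-ol | COc1ccc([C@@H]2C[C@@H](O)c3c(OCOC)cc(OC)c(CC=C(C)C)c3O2)cc1O[Si](C)(C)C(C)(C)C
F12 | step 10 | (2S)-2-[3-(tert-butyldimethylsilyloxy)-4-methoxyphenyl]-7-methoxy-5-(methoxymethoxy)-8-(3-methylbut-2-en-1-yl)chroman-4-one | COc1ccc([C@@H]2CC(=O)c3c(OCOC)cc(OC)c(CC=C(C)C)c3O2)cc1O[Si](C)(C)C(C)(C)C
F13 | step 10 | (2S)-2-[3-(tert-butyldimethylsilyloxy)-4-methoxyphenyl]-5-hydroxy-7-methoxy-8-(3-methylbut-2-en-1-yl)chroman-4-one | COc1ccc([C@@H]2CC(=O)c3c(O)cc(OC)c(CC=C(C)C)c3O2)cc1O[Si](C)(C)C(C)(C)C
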